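## Structural features

The target is a flavonol. Ring A (C4a–C8a, hydroxyls on C5 and C7) is fused to the pyranone ring C (O1, C2, C3, C4=O), and ring B (C1'–C6') is attached to C2 by the single bond C2–C1'. The molecule has no stereocentre, so none stand next to each other; the only ones met in the route are transient and disappear on aromatisation. Of the five peripheral oxygens, the enol oxygen O3 on ring C and the phenol oxygen O3' on ring B carry hydrogen sulfate groups, while O5, O7 and O4' are free. The sulfate half-esters are the fragile groups: they hydrolyse under acid, the O3 ester is an enol sulfate and a good leaving group, and the unmasked ring B is an easily oxidised ortho-dioxygenated arene. The carbon skeleton is simple; the real difficulty is telling five hydroxyls apart, above all the neighbours O3' and O4', and bringing the sulfates in at the very end. The key step exploits the fact that ring B is bound through C1' only, with its oxygens at C4' (para) and C3' (meta). Cutting C1'–C2' and C5'–C6' leaves an alkyne on C2 and a 2-silyloxydiene, whose oxygen becomes O4' at ketone level. The silyl enol ether C3'=C4' that remains is where O3' can be added separately as an sp3 hydroxyl.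

## Logic of the disconnections

**22 to 21.** The three O–CH2Ph bonds at O5, O7 and O4' are cut last. The sulfate half-esters tolerate neither acid nor strong nucleophiles, and hydrogenolysis is neutral. The forward step must cleave three benzyl ethers without touching the S–O esters, with the sulfates kept as salts.

**21 to 20.** The bonds O3–S and O3'–S are cut together, since both sulfates are alike and can go onto the only two free hydroxyls in one operation. The problem becomes a tribenzylated flavonol. The forward step must sulfate the hydrogen-bonded O3–H exhaustively.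

**20 to 19 to 18.** The two acetal bonds O3–CH2 and O3'–CH2 are cut, then the O4'–benzyl bond. Using the same acetal on both oxygens means one acid step frees exactly the two positions to be sulfated. Benzyl on O4' leaves later with those on O5 and O7. This demands that O4' be the only free hydroxyl in 18.

**18 to 17.** No skeletal bond is cut; two hydrogens are added back to ring B. At the cyclohexenone level O4' is a ketone and O3' an ether on sp3 carbon, so the two oxygens differ in kind. The forward dehydrogenation must not expel O3'.

**17 to 16 to 14.** The acetal on O3' is removed and then the C3'–O bond is cut. C3' is the nucleophilic carbon of a silyl enol ether, so the oxygen can be delivered there and nowhere else. 14 then has a single oxygen on ring B and no stereochemistry. The oxidant must choose the enol ether over two other C=C bonds.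

**14 to 11 and 13.** The bonds C1'–C2' and C5'–C6' are cut. This removes ring B completely and leaves a chromone carrying a two-carbon alkyne and a four-carbon diene. The forward cycloaddition must place the silyloxy carbon para to C1'.

**13 to 12.** The O–Si bond is cut; the diene is the silyl enol ether of a commodity enone.

**11 to 10 to 8 and 9.** The C(sp)–Si bond is cut, then the C2–C(sp) bond. The silyl cap lets the reactive enynone be stored and released only when needed. The coupling needs a C2 halide that enters oxidative addition readily.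

**8 to 7 to 6.** The C2–I bond and the acetal bond on O3 are cut. The acetal directs metalation to C2, the only ring C–H left on the pyranone. The base must not add to C2.

**6 to 4.** The C3–O bond is cut. The unsubstituted chromone is oxygenated at C3 through its 2,3-oxirane. The oxidant must be neutral so that the benzyl ethers and the pyranone survive.

**4 to 2 (through 3).** The bonds C2–C3 and O1–C2 are cut. A one-carbon amide acetal supplies C2 to the methyl ketone and the free ortho-hydroxyl closes ring C.

**2 to 1.** Two O–benzyl bonds are cut. The third hydroxyl stays free because it is chelated to the ketone, and it is the one needed for ring closure.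

## Other disconnections considered

**Alternative 1:** The cut is the O1–C8a bond, made while ring C is a non-aromatic pyranone and ring A does not yet exist.

- **Forward key step:** racemic [4-(benzyloxy)-3-(methoxymethoxy)phenyl](furan-2-yl)methanol A2 would be methoxylated at the anode with bromide as mediator and then hydrolysed. The carbinol oxygen closes on the former furan carbon and gives 2-[4-(benzyloxy)-3-(methoxymethoxy)phenyl]-6-hydroxy-2H-pyran-3(6H)-one A1 (Achmatowicz rearrangement).
- **In favour:** the oxidation needs no stoichiometric oxidant and scales well. A1 already carries the C3 oxygen at the right carbon and a ring B whose two oxygens are differentiated from a purchasable catechol monoether.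
- **Against:** A1 has no ring A. The carbons that become C4a and C8a are an enone β-carbon and a lactol carbon, C4 is a CH that must still become the carbonyl, and C2 is sp3. The cheapest part of the target, the phloroglucinol ring, would have to be annulated from four carbons with two oxygens and then aromatised.
- **Comparison:** on mechanism the alternative is the better of the two at its key step, since the furan-to-pyranone rearrangement is on firmer ground than a cycloaddition to a weakly activated alkyne. On structure it builds the easiest ring the hardest way, where the chosen plan buys rings A and most of C in 1. On step economy it should be clearly longer; the end game from 20 onward would be the same.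

**Alternative 2:** The cut is C4–C4a.

- **Forward key step:** (2E)-2-(allyloxy)-3-[3-(allyloxy)-4-(benzyloxy)phenyl]-3-[3,5-bis(benzyloxy)phenoxy]prop-2-enoic acid A4 is activated as a mixed anhydride formed in situ. It acylates the aryloxy ring ortho to the ether oxygen and gives 3-(allyloxy)-2-[3-(allyloxy)-4-(benzyloxy)phenyl]-5,7-bis(benzyloxy)-4H-chromen-4-one A3.
- **In favour:** the aryloxy ring comes from the symmetrical 3,5-bis(benzyloxy)phenol A5, so both ortho positions are the same and there is no regiochemical question. The arene is strongly activated, and no ring needs a change of oxidation level. Allyl on O3 and O3' is orthogonal to benzyl, so one deallylation with zerovalent palladium would lead from A3 straight to 20.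
- **Against:** A4 is a tetrasubstituted alkene bearing three heteroatom groups. It must be made with the carboxyl cis to the aryloxy group, from an α-alkoxy-β-keto ester and A5 over several steps. The O3'/O4' pattern must again be bought or set by selective alkylation.
- **Comparison:** this is the strongest competitor. On mechanism it is the better plan, an intramolecular acylation of an activated arene against an unproven dienophile. Its end game from A3 is also shorter than the seven steps needed after 14. On structure the chosen plan is better in principle, because the O3'/O4' difference follows from the way ring B is made; in practice the two are equal if the monobenzyl catechol acid is purchasable. Overall step count should be similar.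

**Alternative 3:** The cut removes ring A through four bonds (C8–C8a, C7–C8, C5–C6, C4a–C5).

- **Forward key step:** irradiation of 6-[4-(benzyloxy)-3-(methoxymethoxy)phenyl]-2-(diazoacetyl)-5-(methoxymethoxy)-4H-pyran-4-one A7 triggers a Wolff rearrangement to a vinylketene. This adds (triisopropylsilyloxy)(trimethylsilyl)acetylene A8 in a (2+2) sense; four-electron ring opening and six-electron electrocyclisation then give 2-[4-(benzyloxy)-3-(methoxymethoxy)phenyl]-5-hydroxy-3-(methoxymethoxy)-7-(triisopropylsilyloxy)-6-(trimethylsilyl)-4H-chromen-4-one A6.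
- **In favour:** A7 derives from the cheap comenic acid A9. Four skeletal bonds form in one flask, and ring A arrives aromatic with O5 and O7 already different.
- **Against:** the plan builds the ring that the cheapest starting material already contains. It needs a diazoalkane-based homologation, the 4-pyranone chromophore has photochemistry of its own, and the C6 silyl and O7 silyl groups must be removed and O5/O7 benzylated before 20 is reached. The O3'/O4' pattern again comes from outside.
- **Comparison:** on mechanism the alternative is the better one in bond economy, four bonds against two, and it gives an arene directly where the chosen plan needs a later dehydrogenation. On structure it solves a differentiation (O5 against O7) that the target does not need, while the chosen plan solves the one it does need. On step economy the protecting-group corrections after A6 should make it at least as long, and probably longer.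

Key step: step 9

Assumption: the sulfates are written as free hydrogen sulfates, but 21 and 22 are made and handled as salts (pyridinium, then sodium); 22 is put into the acid form only at the end on a cold H+ exchange resin.

Remark on the precursor: in 14 the silyloxy carbon is C4' and the enol ether bond is C3'=C4', which is the constitution needed, so the key-step structures are used unchanged. 11 keeps benzyl on O5/O7 and the methoxymethyl acetal on O3; because a terminal enynone is prone to addition and oligomerisation, it is stored as the C-silyl form 10 and released just before the cycloaddition.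

## Route

Step 1
Reactants: 1 2',4',6'-trihydroxyacetophenone (phloroacetophenone)
Product: 2 1-[2,4-bis(benzyloxy)-6-hydroxyphenyl]ethan-1-one
Conditions: BnBr (2.1 equiv), K2CO3 (2.2 equiv), DMF, 0 °C → rt
Reagents that add atoms: benzyl bromide, BrCc1ccccc1
Why: Williamson ether synthesis; the para hydroxyl and one ortho hydroxyl are alkylated, after which the last hydroxyl is locked in a hydrogen bond to the ketone and should resist a third alkylation with this stoichiometry.

Step 2
Reactants: 2 1-[2,4-bis(benzyloxy)-6-hydroxyphenyl]ethan-1-one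
Product: 4 5,7-bis(benzyloxy)-4H-chromen-4-one, via enaminone 3 (not isolated)
Conditions: Me2NCH(OMe)2 (2 equiv), toluene, 95 °C; evaporate; aq. HCl (2 M), CH2Cl2, 40 °C
Reagents that add atoms: N,N-dimethylformamide dimethyl acetal, COC(OC)N(C)C
Why: Enaminone route to chromones: the methyl ketone condenses with the amide acetal, and acid then promotes conjugate addition of the phenol and loss of dimethylamine to close ring C.

Step 3
Reactants: 4 5,7-bis(benzyloxy)-4H-chromen-4-one
Product: 6 5,7-bis(benzyloxy)-3-hydroxy-4H-chromen-4-one, via 2,3-epoxychromanone 5 (not isolated)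
Conditions: DMDO (ca. 0.08 M in acetone, 1.3 equiv), CH2Cl2, 0 °C; evaporate; p-TsOH·H2O (5 mol %), CH2Cl2, rt
Reagents that add atoms: dimethyldioxirane, CC1(C)OO1
Why: Neutral dioxirane epoxidation of the chromone C2=C3 bond, then acid-catalysed oxirane opening at the acetal carbon C2 (cation stabilised by O1) and loss of H3, which should give the 3-hydroxychromone; the two transient stereocentres are erased.

Step 4
Reactants: 6 5,7-bis(benzyloxy)-3-hydroxy-4H-chromen-4-one
Product: 7 5,7-bis(benzyloxy)-3-(methoxymethoxy)-4H-chromen-4-one
Conditions: MOMCl (1.5 equiv), i-Pr2NEt (2 equiv), CH2Cl2, 0 °C → rt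
Reagents that add atoms: chloromethyl methyl ether, COCCl
Why: O-alkylation of the acidic enol hydroxyl to the acetal; this group directs the next metalation and is later removed together with the acetal on O3'.

Step 5
Reactants: 7 5,7-bis(benzyloxy)-3-(methoxymethoxy)-4H-chromen-4-one
Product: 8 5,7-bis(benzyloxy)-2-iodo-3-(methoxymethoxy)-4H-chromen-4-one
Conditions: lithium 2,2,6,6-tetramethylpiperidide (1.2 equiv), THF, −78 °C, 30 min; then I2 (1.3 equiv), −78 → −30 °C
Reagents that add atoms: iodine, II
Why: Directed metalation followed by iodinolysis: C2–H is the only pyranone C–H, lies between O1 and the chelating acetal oxygen, and a hindered amide should deprotonate it without adding to C2.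

Step 6
Reactants: 8 5,7-bis(benzyloxy)-2-iodo-3-(methoxymethoxy)-4H-chromen-4-one; 9 ethynyl(trimethyl)silane (trimethylsilylacetylene)
Product: 10 5,7-bis(benzyloxy)-3-(methoxymethoxy)-2-[(trimethylsilyl)ethynyl]-4H-chromen-4-one
Conditions: PdCl2(PPh3)2 (3 mol %), CuI (5 mol %), Et3N (3 equiv), THF, rt
Reagents that add atoms: none
Why: Sonogashira coupling; the C2–I bond is a β-iodo enone and should add to zerovalent palladium at room temperature, and the tertiary amine is not nucleophilic enough to attack C2.

Step 7
Reactants: 10 5,7-bis(benzyloxy)-3-(methoxymethoxy)-2-[(trimethylsilyl)ethynyl]-4H-chromen-4-one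
Product: 11 5,7-bis(benzyloxy)-2-ethynyl-3-(methoxymethoxy)-4H-chromen-4-one
Conditions: n-Bu4NF (1.1 equiv), AcOH (1.3 equiv), THF, −20 → 0 °C; used at once
Reagents that add atoms: none
Why: Fluoride-induced protodesilylation of the alkynylsilane; buffering with acetic acid should prevent base-induced addition to the terminal enynone.

Step 8
Reactants: 12 but-3-en-2-one (methyl vinyl ketone)
Product: 13 2-(tert-butyldimethylsilyloxy)buta-1,3-diene
Conditions: TBSOTf (1.05 equiv), Et3N (1.3 equiv), Et2O, 0 °C → rt; distil
Reagents that add atoms: tert-butyldimethylsilyl trifluoromethanesulfonate, CC(C)(C)[Si](C)(C)OS(=O)(=O)C(F)(F)F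
Why: Soft enolisation and O-silylation of the enone on its methyl side, a standard preparation of 2-silyloxydienes.

Step 9
Reactants: 11 5,7-bis(benzyloxy)-2-ethynyl-3-(methoxymethoxy)-4H-chromen-4-one; 13 2-(tert-butyldimethylsilyloxy)buta-1,3-diene
Product: 14 5,7-bis(benzyloxy)-2-[4-(tert-butyldimethylsilyloxy)cyclohexa-1,4-dien-1-yl]-3-(methoxymethoxy)-4H-chromen-4-one
Conditions: 13 (4 equiv), BHT (5 mol %), degassed toluene (0.3 M), sealed tube, 130 °C, argon, base-washed glassware; quick filtration over Et3N-deactivated silica
Reagents that add atoms: none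
Why: A thermal, concerted but asynchronous (4+2) cycloaddition of normal electron demand: the diene HOMO is largest at the CH2 next to the silyloxy carbon and the LUMO of 11 is largest at the terminal alkyne carbon, the δ position of the C4=O/C3=C2/alkyne system, so these atoms bond first (C5'–C6') while the other diene terminus closes on the inner alkyne carbon (C1'–C2'). The closest known reaction type is the Diels–Alder reaction of 2-silyloxybuta-1,3-dienes with ynones and propiolates, which gives 4-substituted 1-silyloxycyclohexa-1,4-dienes. Ring B is closed by the cycloaddition itself, suprafacially on both partners, with both σ bonds formed in one kinetic step. No stereocentre is created, since every ring carbon of 14 is sp2 or CH2. The step needs regioselectivity (silyloxy carbon para, not meta, to C1'), which the single donor of 13 matched with the polarisation of the alkyne should secure. It needs chemoselectivity for the alkyne over the pyranone C2=C3 bond, which is tetrasubstituted and part of a vinylogous ester. It also needs the adduct to survive, so acid and oxygen are excluded to keep the silyl enol ether from hydrolysis and the 1,4-diene from oxidation to the arene. A second addition is not expected, because the new C1'=C6' bond is a trisubstituted alkene and a much poorer dienophile than the alkyne.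

Step 10
Reactants: 14 5,7-bis(benzyloxy)-2-[4-(tert-butyldimethylsilyloxy)cyclohexa-1,4-dien-1-yl]-3-(methoxymethoxy)-4H-chromen-4-one
Product: 16 5,7-bis(benzyloxy)-2-(5-hydroxy-4-oxocyclohex-1-en-1-yl)-3-(methoxymethoxy)-4H-chromen-4-one (racemic), via silyloxy-oxirane 15 (not isolated)
Conditions: DMDO (1.05 equiv, acetone), CH2Cl2, −78 → −40 °C; then n-Bu4NF (1.1 equiv), AcOH (1.5 equiv), THF, −40 → 0 °C
Reagents that add atoms: dimethyldioxirane, CC1(C)OO1
Why: Rubottom oxidation: the silyl enol ether is by far the most electron-rich alkene, since C1'=C6' and C2=C3 are both conjugated to the pyranone carbonyl, and buffered fluoride opens the silyloxy-oxirane to the α-hydroxy ketone. The new stereocentre C3' forms as a racemate and needs no control because it is erased in step 12.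

Step 11
Reactants: 16 5,7-bis(benzyloxy)-2-(5-hydroxy-4-oxocyclohex-1-en-1-yl)-3-(methoxymethoxy)-4H-chromen-4-one
Product: 17 5,7-bis(benzyloxy)-3-(methoxymethoxy)-2-[5-(methoxymethoxy)-4-oxocyclohex-1-en-1-yl]-4H-chromen-4-one (racemic)
Conditions: MOMCl (2 equiv), i-Pr2NEt (3 equiv), n-Bu4NI (cat.), CH2Cl2, 0 °C → rt
Reagents that add atoms: chloromethyl methyl ether, COCCl
Why: Acetal protection of the only free hydroxyl under weakly basic conditions; any shift of the ring double bond would be harmless, because all such isomers converge in the next step.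

Step 12
Reactants: 17 5,7-bis(benzyloxy)-3-(methoxymethoxy)-2-[5-(methoxymethoxy)-4-oxocyclohex-1-en-1-yl]-4H-chromen-4-one
Product: 18 5,7-bis(benzyloxy)-2-[4-hydroxy-3-(methoxymethoxy)phenyl]-3-(methoxymethoxy)-4H-chromen-4-one
Conditions: DDQ (1.2 equiv), 2,4,6-collidine (2 equiv), toluene, rt → 50 °C, argon
Reagents that add atoms: none
Why: Dehydrogenative aromatisation of a cyclohexenone with a quinone: base-assisted enolisation through the allylic α-hydrogen at C5' gives a dienol, hydride is taken from C2' and the proton lost from C3'. Keeping the medium non-acidic should prevent ionisation of the C3' ether, which has no base-induced elimination pathway.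

Step 13
Reactants: 18 5,7-bis(benzyloxy)-2-[4-hydroxy-3-(methoxymethoxy)phenyl]-3-(methoxymethoxy)-4H-chromen-4-one
Product: 19 5,7-bis(benzyloxy)-2-[4-(benzyloxy)-3-(methoxymethoxy)phenyl]-3-(methoxymethoxy)-4H-chromen-4-one
Conditions: BnBr (1.2 equiv), K2CO3 (1.5 equiv), DMF, rt
Reagents that add atoms: benzyl bromide, BrCc1ccccc1
Why: Williamson etherification of the only free phenol; the acetal on O3' cannot migrate, so the O3'/O4' distinction is kept.

Step 14
Reactants: 19 5,7-bis(benzyloxy)-2-[4-(benzyloxy)-3-(methoxymethoxy)phenyl]-3-(methoxymethoxy)-4H-chromen-4-one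
Product: 20 5,7-bis(benzyloxy)-2-[4-(benzyloxy)-3-hydroxyphenyl]-3-hydroxy-4H-chromen-4-one
Conditions: HCl (ca. 2 M, from AcCl in MeOH), MeOH/CH2Cl2, rt → 40 °C
Reagents that add atoms: none
Why: Acid-catalysed acetal exchange with methanol removes both methoxymethyl groups (enol O3 and aryl O3'); the benzyl ethers should persist under these mild conditions.

Step 15
Reactants: 20 5,7-bis(benzyloxy)-2-[4-(benzyloxy)-3-hydroxyphenyl]-3-hydroxy-4H-chromen-4-one
Product: 21 5,7-bis(benzyloxy)-2-[4-(benzyloxy)-3-(sulfooxy)phenyl]-4-oxo-4H-chromen-3-yl hydrogen sulfate (handled as disodium salt)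
Conditions: SO3·pyridine (8 equiv), pyridine, 55 °C; aq. NaHCO3 to pH 8; reversed-phase chromatography
Reagents that add atoms: sulfur trioxide–pyridine complex, O=S(=O)([O-])[n+]1ccccc1
Why: O-sulfonation of hydroxyl groups by an amine–SO3 complex; only O3 and O3' are free, and excess reagent with gentle heating should overcome the hydrogen bond that holds O3–H to the carbonyl.

Step 16
Reactants: 21 5,7-bis(benzyloxy)-2-[4-(benzyloxy)-3-(sulfooxy)phenyl]-4-oxo-4H-chromen-3-yl hydrogen sulfate (disodium salt)
Product: 22 quercetin 3,3'-bissulfate, 2-[4-hydroxy-3-(sulfooxy)phenyl]-5,7-dihydroxy-4-oxo-4H-chromen-3-yl hydrogen sulfate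
Conditions: H2 (1 atm), 10% Pd/C, MeOH/H2O (trace NaHCO3), rt; filter; Dowex 50W (H+ form), 0 °C; freeze-dry
Reagents that add atoms: none
Why: Catalytic hydrogenolysis of the three benzyl ethers under neutral conditions, to which sulfate half-ester salts are inert; brief cold ion exchange then gives the acid form.

## Compound list

1 | 2',4',6'-trihydroxyacetophenone (phloroacetophenone) | CC(=O)c1c(O)cc(O)cc1O | starting material
2 | 1-[2,4-bis(benzyloxy)-6-hydroxyphenyl]ethan-1-one | CC(=O)c1c(O)cc(OCc2ccccc2)cc1OCc1ccccc1 | intermediate
3 | (2E)-1-[2,4-bis(benzyloxy)-6-hydroxyphenyl]-3-(dimethylamino)prop-2-en-1-one | CN(C)/C=C/C(=O)c1c(O)cc(OCc2ccccc2)cc1OCc1ccccc1 | intermediate (not isolated)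
4 | 5,7-bis(benzyloxy)-4H-chromen-4-one | O=c1ccoc2cc(OCc3ccccc3)cc(OCc3ccccc3)c12 | intermediate
5 | 5,7-bis(benzyloxy)-2,3-epoxy-2,3-dihydro-4H-chromen-4-one (cis-fused oxirane, racemic, one enantiomer drawn) | O=C1[C@@H]2O[C@@H]2Oc2cc(OCc3ccccc3)cc(OCc3ccccc3)c21 | intermediate (not isolated)
6 | 5,7-bis(benzyloxy)-3-hydroxy-4H-chromen-4-one | O=c1c(O)coc2cc(OCc3ccccc3)cc(OCc3ccccc3)c12 | intermediate
7 | 5,7-bis(benzyloxy)-3-(methoxymethoxy)-4H-chromen-4-one | COCOc1coc2cc(OCc3ccccc3)cc(OCc3ccccc3)c2c1=O | intermediate
8 | 5,7-bis(benzyloxy)-2-iodo-3-(methoxymethoxy)-4H-chromen-4-one | COCOc1c(I)oc2cc(OCc3ccccc3)cc(OCc3ccccc3)c2c1=O | intermediate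
9 | ethynyl(trimethyl)silane (trimethylsilylacetylene) | C#C[Si](C)(C)C | starting material
10 | 5,7-bis(benzyloxy)-3-(methoxymethoxy)-2-[(trimethylsilyl)ethynyl]-4H-chromen-4-one | COCOc1c(C#C[Si](C)(C)C)oc2cc(OCc3ccccc3)cc(OCc3ccccc3)c2c1=O | intermediate
11 | 5,7-bis(benzyloxy)-2-ethynyl-3-(methoxymethoxy)-4H-chromen-4-one | C#Cc1oc2cc(OCc3ccccc3)cc(OCc3ccccc3)c2c(=O)c1OCOC | intermediate
12 | but-3-en-2-one (methyl vinyl ketone) | CC(=O)C=C | starting material
13 | 2-(tert-butyldimethylsilyloxy)buta-1,3-diene | C=CC(=C)O[Si](C)(C)C(C)(C)C | intermediate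
14 | 5,7-bis(benzyloxy)-2-[4-(tert-butyldimethylsilyloxy)cyclohexa-1,4-dien-1-yl]-3-(methoxymethoxy)-4H-chromen-4-one | CC(C)(C)[Si](C)(C)OC1=CCC(=CC1)c1oc2cc(OCc3ccccc3)cc(OCc3ccccc3)c2c(=O)c1OCOC | intermediate
15 | 5,7-bis(benzyloxy)-2-[6-(tert-butyldimethylsilyloxy)-7-oxabicyclo[4.1.0]hept-3-en-3-yl]-3-(methoxymethoxy)-4H-chromen-4-one (oxirane on the former C3'=C4' bond, cis-fused, racemic, one enantiomer drawn) | COCOc1c(C2=CC[C@]3(O[Si](C)(C)C(C)(C)C)O[C@@H]3C2)oc2cc(OCc3ccccc3)cc(OCc3ccccc3)c2c1=O | intermediate (not isolated)
16 | 5,7-bis(benzyloxy)-2-(5-hydroxy-4-oxocyclohex-1-en-1-yl)-3-(methoxymethoxy)-4H-chromen-4-one (racemic) | COCOc1c(C2=CCC(=O)C(O)C2)oc2cc(OCc3ccccc3)cc(OCc3ccccc3)c2c1=O | intermediate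
17 | 5,7-bis(benzyloxy)-3-(methoxymethoxy)-2-[5-(methoxymethoxy)-4-oxocyclohex-1-en-1-yl]-4H-chromen-4-one (racemic) | COCOc1c(C2=CCC(=O)C(OCOC)C2)oc2cc(OCc3ccccc3)cc(OCc3ccccc3)c2c1=O | intermediate
18 | 5,7-bis(benzyloxy)-2-[4-hydroxy-3-(methoxymethoxy)phenyl]-3-(methoxymethoxy)-4H-chromen-4-one | COCOc1c(-c2ccc(O)c(OCOC)c2)oc2cc(OCc3ccccc3)cc(OCc3ccccc3)c2c1=O | intermediate
19 | 5,7-bis(benzyloxy)-2-[4-(benzyloxy)-3-(methoxymethoxy)phenyl]-3-(methoxymethoxy)-4H-chromen-4-one | COCOc1c(-c2ccc(OCc3ccccc3)c(OCOC)c2)oc2cc(OCc3ccccc3)cc(OCc3ccccc3)c2c1=O | intermediate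
20 | 5,7-bis(benzyloxy)-2-[4-(benzyloxy)-3-hydroxyphenyl]-3-hydroxy-4H-chromen-4-one | O=c1c(O)c(-c2ccc(OCc3ccccc3)c(O)c2)oc2cc(OCc3ccccc3)cc(OCc3ccccc3)c12 | intermediate
21 | 5,7-bis(benzyloxy)-2-[4-(benzyloxy)-3-(sulfooxy)phenyl]-4-oxo-4H-chromen-3-yl hydrogen sulfate (handled as disodium salt) | O=c1c(OS(=O)(=O)O)c(-c2ccc(OCc3ccccc3)c(OS(=O)(=O)O)c2)oc2cc(OCc3ccccc3)cc(OCc3ccccc3)c12 | intermediate
22 | quercetin 3,3'-bissulfate | O=c1c(OS(=O)(=O)O)c(-c2ccc(O)c(OS(=O)(=O)O)c2)oc2cc(O)cc(O)c12 | target

## Step count and least certain steps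

Total: 16 steps. Longest linear sequence: 15 steps (steps 1–7 and 9–16); step 8 is a one-step side branch.

**Step 9 (key step).** The most likely failure is a cycloaddition that is too slow. The alkyne is activated only through the C2=C3–C4=O relay, and donation from O1, O3, O5 and O7 weakens that relay. Thermal oligomerisation of 13, polymerisation of 11, or air oxidation of the adduct to the arene (which would destroy the enol ether needed for O3') could then take over. The fallback gives up the cycloaddition and brings ring B in as an arene; it sets out from 8 and comes back at 20. Purchased 2-(benzyloxy)-5-bromobenzaldehyde F1 would be borylated (B2pin2, PdCl2(dppf), KOAc, dioxane, 80 °C) to 2-(benzyloxy)-5-(4,4,5,5-tetramethyl-1,3,2-dioxaborolan-2-yl)benzaldehyde F2. Anhydrous Suzuki–Miyaura coupling with 8 (Pd(PPh3)4, K3PO4, dioxane, 80 °C) would give 2-(benzyloxy)-5-[5,7-bis(benzyloxy)-3-(methoxymethoxy)-4-oxo-4H-chromen-2-yl]benzaldehyde F3. Baeyer–Villiger oxidation (mCPBA, NaHCO3, CH2Cl2) would give 2-(benzyloxy)-5-[5,7-bis(benzyloxy)-3-(methoxymethoxy)-4-oxo-4H-chromen-2-yl]phenyl formate F4. HCl in MeOH would then remove the formyl group and the acetal on O3 together to give 20.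

**Step 10.** The risks are over-oxidation at the other two C=C bonds or the bis-allylic CH2 groups, and loss of the sensitive β,γ-unsaturated α-ketol through isomerisation or air aromatisation during handling. The fallback introduces O3' after aromatisation instead; it sets out from 14 and comes back at 20. DDQ in toluene at rt should give 5,7-bis(benzyloxy)-2-[4-(tert-butyldimethylsilyloxy)phenyl]-3-(methoxymethoxy)-4H-chromen-4-one F5, and n-Bu4NF would give 5,7-bis(benzyloxy)-2-(4-hydroxyphenyl)-3-(methoxymethoxy)-4H-chromen-4-one F6. Ortho-formylation (MgCl2, Et3N, paraformaldehyde, MeCN, reflux; the two ortho positions are equivalent) would give 5-[5,7-bis(benzyloxy)-3-(methoxymethoxy)-4-oxo-4H-chromen-2-yl]-2-hydroxybenzaldehyde F7. Benzylation (BnBr, K2CO3, DMF) leads to 2-(benzyloxy)-5-[5,7-bis(benzyloxy)-3-(methoxymethoxy)-4-oxo-4H-chromen-2-yl]benzaldehyde F3, which is carried through 2-(benzyloxy)-5-[5,7-bis(benzyloxy)-3-(methoxymethoxy)-4-oxo-4H-chromen-2-yl]phenyl formate F4 to 20 as above.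

**Step 12.** The risk is loss of the C3' oxygen. If the quinone-derived hydroquinone makes the medium acidic, the dienol can ionise at C3' and aromatise by elimination instead of dehydrogenation; slow enolisation could also force temperatures at which benzyl ethers are attacked. The fallback oxidises at the silyl dienol ether level; it sets out from 17 and comes back at 19, bypassing 18. NaN(SiMe3)2 and TBSCl in THF at −78 °C should give 5,7-bis(benzyloxy)-2-[4-(tert-butyldimethylsilyloxy)-5-(methoxymethoxy)cyclohexa-1,3-dien-1-yl]-3-(methoxymethoxy)-4H-chromen-4-one F8. DDQ with 2,4,6-collidine at 0 °C would give 5,7-bis(benzyloxy)-2-[4-(tert-butyldimethylsilyloxy)-3-(methoxymethoxy)phenyl]-3-(methoxymethoxy)-4H-chromen-4-one F9. CsF and BnBr in DMF would then desilylate and benzylate in one flask to give 19.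

**Step 3.** The risks are incomplete epoxidation of a C2=C3 bond deactivated by the carbonyl, slow oxidation of benzylic C–H bonds by excess dioxirane, and ring opening of the oxirane by adventitious water instead of isomerisation. The fallback puts the oxygen on C3 by way of a formyl group; it sets out from 2 and comes back at 6. Vilsmeier–Haack reaction (POCl3, DMF, 0 → 50 °C) should give 5,7-bis(benzyloxy)-4-oxo-4H-chromene-3-carbaldehyde F10. Baeyer–Villiger oxidation (mCPBA, CH2Cl2) would give 5,7-bis(benzyloxy)-4-oxo-4H-chromen-3-yl formate F11, and methanolysis (Et3N, MeOH) would give 6.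

**Step 15.** The risks are incomplete sulfation of the hydrogen-bonded O3–H, which would leave the O3' monosulfate, and hydrolysis of the enol sulfate during isolation of a very polar salt. The fallback uses protected sulfate diesters; it sets out from 20 and comes back at 21. 2,2,2-Trichloroethyl chlorosulfate with Et3N and DMAP in THF should give the neutral, chromatographable 5,7-bis(benzyloxy)-2-{4-(benzyloxy)-3-[(2,2,2-trichloroethoxy)sulfonyloxy]phenyl}-4-oxo-4H-chromen-3-yl 2,2,2-trichloroethyl sulfate F12. Zn and HCO2NH4 in MeOH would then remove the trichloroethyl groups reductively and give 21 as its ammonium salt.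

## Further compounds

F1 | step 9 | 2-(benzyloxy)-5-bromobenzaldehyde | O=Cc1cc(Br)ccc1OCc1ccccc1
F2 | step 9 | 2-(benzyloxy)-5-(4,4,5,5-tetramethyl-1,3,2-dioxaborolan-2-yl)benzaldehyde | O=Cc1cc(B2OC(C)(C)C(C)(C)O2)ccc1OCc1ccccc1
F3 | step 9 | 2-(benzyloxy)-5-[5,7-bis(benzyloxy)-3-(methoxymethoxy)-4-oxo-4H-chromen-2-yl]benzaldehyde | COCOc1c(-c2ccc(OCc3ccccc3)c(C=O)c2)oc2cc(OCc3ccccc3)cc(OCc3ccccc3)c2c1=O
F4 | step 9 | 2-(benzyloxy)-5-[5,7-bis(benzyloxy)-3-(methoxymethoxy)-4-oxo-4H-chromen-2-yl]phenyl formate | COCOc1c(-c2ccc(OCc3ccccc3)c(OC=O)c2)oc2cc(OCc3ccccc3)cc(OCc3ccccc3)c2c1=O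
F5 | step 10 | 5,7-bis(benzyloxy)-2-[4-(tert-butyldimethylsilyloxy)phenyl]-3-(methoxymethoxy)-4H-chromen-4-one | COCOc1c(-c2ccc(O[Si](C)(C)C(C)(C)C)cc2)oc2cc(OCc3ccccc3)cc(OCc3ccccc3)c2c1=O
F6 | step 10 | 5,7-bis(benzyloxy)-2-(4-hydroxyphenyl)-3-(methoxymethoxy)-4H-chromen-4-one | COCOc1c(-c2ccc(O)cc2)oc2cc(OCc3ccccc3)cc(OCc3ccccc3)c2c1=O
F7 | step 10 | 5-[5,7-bis(benzyloxy)-3-(methoxymethoxy)-4-oxo-4H-chromen-2-yl]-2-hydroxybenzaldehyde | COCOc1c(-c2ccc(O)c(C=O)c2)oc2cc(OCc3ccccc3)cc(OCc3ccccc3)c2c1=O
F8 | step 12 | 5,7-bis(benzyloxy)-2-[4-(tert-butyldimethylsilyloxy)-5-(methoxymethoxy)cyclohexa-1,3-dien-1-yl]-3-(methoxymethoxy)-4H-chromen-4-one (racemic) | COCOc1c(C2=CC=C(O[Si](C)(C)C(C)(C)C)C(OCOC)C2)oc2cc(OCc3ccccc3)cc(OCc3ccccc3)c2c1=O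
F9 | step 12 | 5,7-bis(benzyloxy)-2-[4-(tert-butyldimethylsilyloxy)-3-(methoxymethoxy)phenyl]-3-(methoxymethoxy)-4H-chromen-4-one | COCOc1c(-c2ccc(O[Si](C)(C)C(C)(C)C)c(OCOC)c2)oc2cc(OCc3ccccc3)cc(OCc3ccccc3)c2c1=O
F10 | step 3 | 5,7-bis(benzyloxy)-4-oxo-4H-chromene-3-carbaldehyde | O=Cc1coc2cc(OCc3ccccc3)cc(OCc3ccccc3)c2c1=O
F11 | step 3 | 5,7-bis(benzyloxy)-4-oxo-4H-chromen-3-yl formate | O=COc1coc2cc(OCc3ccccc3)cc(OCc3ccccc3)c2c1=O
F12 | step 15 | 5,7-bis(benzyloxy)-2-{4-(benzyloxy)-3-[(2,2,2-trichloroethoxy)sulfonyloxy]phenyl}-4-oxo-4H-chromen-3-yl 2,2,2-trichloroethyl sulfate | O=c1c(OS(=O)(=O)OCC(Cl)(Cl)Cl)c(-c2ccc(OCc3ccccc3)c(OS(=O)(=O)OCC(Cl)(Cl)Cl)c2)oc2cc(OCc3ccccc3)cc(OCc3ccccc3)c12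
A1 | alternative 1 | 2-[4-(benzyloxy)-3-(methoxymethoxy)phenyl]-6-hydroxy-2H-pyran-3(6H)-one (racemic, both anomers) | O=C1C=CC(O)OC1c1ccc(OCc2ccccc2)c(OCOC)c1
A2 | alternative 1 | [4-(benzyloxy)-3-(methoxymethoxy)phenyl](furan-2-yl)methanol (racemic) | OC(c1ccco1)c1ccc(OCc2ccccc2)c(OCOC)c1
A3 | alternative 2 | 3-(allyloxy)-2-[3-(allyloxy)-4-(benzyloxy)phenyl]-5,7-bis(benzyloxy)-4H-chromen-4-one | O=c1c(OCC=C)c(-c2ccc(OCc3ccccc3)c(OCC=C)c2)oc2cc(OCc3ccccc3)cc(OCc3ccccc3)c12
A4 | alternative 2 | (2E)-2-(allyloxy)-3-[3-(allyloxy)-4-(benzyloxy)phenyl]-3-[3,5-bis(benzyloxy)phenoxy]prop-2-enoic acid | OC(=O)/C(OCC=C)=C(\Oc1cc(OCc2ccccc2)cc(OCc2ccccc2)c1)c1ccc(OCc2ccccc2)c(OCC=C)c1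
A5 | alternative 2 | 3,5-bis(benzyloxy)phenol | Oc1cc(OCc2ccccc2)cc(OCc2ccccc2)c1
A6 | alternative 3 | 2-[4-(benzyloxy)-3-(methoxymethoxy)phenyl]-5-hydroxy-3-(methoxymethoxy)-7-(triisopropylsilyloxy)-6-(trimethylsilyl)-4H-chromen-4-one | O=c1c(OCOC)c(-c2ccc(OCc3ccccc3)c(OCOC)c2)oc2cc(O[Si](C(C)C)(C(C)C)C(C)C)c([Si](C)(C)C)c(O)c12
A7 | alternative 3 | 6-[4-(benzyloxy)-3-(methoxymethoxy)phenyl]-2-(diazoacetyl)-5-(methoxymethoxy)-4H-pyran-4-one | [N-]=[N+]=CC(=O)c1cc(=O)c(OCOC)c(-c2ccc(OCc3ccccc3)c(OCOC)c2)o1
A8 | alternative 3 | (triisopropylsilyloxy)(trimethylsilyl)acetylene | C[Si](C)(C)C#CO[Si](C(C)C)(C(C)C)C(C)C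
A9 | alternative 3 | comenic acid (5-hydroxy-4-oxo-4H-pyran-2-carboxylic acid) | O=C(O)c1cc(=O)c(O)co1
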